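The data are simulated from invented constants; scatter was added.

The constant I want from the earlier runs is a time constant: how fast the first step, starting material plus reagent to first product, works on what has been dosed.

| flask | starting material | reagent | remark | time |
|---|---|---|---|---|
| east | 20 mM (fed, over 20 min) | 30 mM | run made earlier |  |
| north-west | 20 mM (fed, over 20 min) | 31 mM | run made earlier |  |
| south-west | 20 mM (fed, over 20 min) | 41 mM | run made earlier |  |
| Saturday's | 20 mM (fed, over 20 min) | 24.0 mM |  | 20 min |
| Thursday's | 20 mM (fed, over 20 min) | 40.0 mM |  | 20 min |
| Monday's | 20 mM (fed, over 20 min) | 50.0 mM |  | 20 min |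

| run | time / min | first product / % | double product / % |
|---|---|---|---|
| east | 1.00 | 0 | 0 |
| east | 2.50 | 2 | 2 |
| east | 6.00 | 6 | 2 |
| east | 15.0 | 22 | 1 |
| north-west | 2.00 | 0 | 1 |
| north-west | 5.00 | 2 | 0 |
| north-west | 10.0 | 11 | 6 |
| north-west | 15.0 | 24 | 0 |
| south-west | 2.00 | 3 | 0 |
| south-west | 5.00 | 3 | 0 |
| south-west | 10.0 | 13 | 0 |
| south-west | 15.0 | 28 | 4 |

(scatter of a reading: 2 percentage points)

- percentages count the whole charge, also what has not yet gone in

- final first product, as a percentage of the starting material charged, for each flask in turn (Saturday's, Thursday's, Monday's)

With reagent held at its starting value the step is pseudo-first-order, so the dosed starting material is a ramp into a first-order lag. If a dose lasts n time constants, which I call turnovers, the share of the charge turned at its end is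

turned = 1 − (1 − exp(−n))/n

For a part-way reading, where a share f of what has gone in is turned, I invert this approximately: u ≈ 2f/(1 − 2f/3).

At 15.0 min the earlier runs average 26.3% of the charge as first plus double product, with reagent at 1.70 charges of starting material. So:

share of what has gone in: 35.1%
so far, in turnovers: 0.917
dose constant g: 0.719

The dose constant g, the turnovers of a whole dose per charge of reagent, is a reading with the scatter in it, and n is g times the reagent ratio.

I take double product to form from first product, and I let its share of the turned grow with the turnovers. At 15.0 min that share reads 6.33%, or 0.0690 per turnover. The mean reading is 1.67% against a scatter of 2 percentage points, so I hold this entry loosely.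

The ledger, in fractions of the starting material charged:

Saturday's: n = 0.863; left 67.0%; double 1.97%; first 31.0%
Thursday's: n = 1.44; left 53.0%; double 4.66%; first 42.3%
Monday's: n = 1.80; left 46.4%; double 6.65%; first 46.9%

The forecast gives 28.5%, 40% and 45%, each below my line, and adds that the “highest reagent level is the least certain”.

The flask gives 29.7%, 39.0% and 42.3% of first product for Saturday's, Thursday's and Monday's.

    reagent + triple product → tetra adduct + released group (k = 0.0140 M⁻¹ s⁻¹)
    reagent + double product → triple product + released group (k = 0.150 M⁻¹ s⁻¹)
    reagent + first product → double product + released group (k = 0.0130 M⁻¹ s⁻¹)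
    starting material + reagent → first product + released group (k = 0.0370 M⁻¹ s⁻¹)

On Monday's my double entry was 6.65%, while double product, triple product and tetra adduct together stand at 11.5%. The dose constant gave Saturday's 67.0% of starting material left, and the flask holds 67% at 20.0 min. On Monday's, 1.80 turnovers gave 46.4% left, and the flask holds 46% at 20.0 min.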